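**Compound numbers used throughout:** 1 tert‑butyl acetoacetate; 2 dimethyl glutaconate; 3 racemic keto triester; 4 syn hydroxy triester; 5 all‑trans δ‑lactone; 6 hydroxymethylene lactone; 7 cyclic methyl acetal; 8 dihydropyran triester; 9 side‑chain acid; 10 hydroxytyrosol; 11 dibenzyl hydroxytyrosol; 12 coupled ester; 13 C3 acid; 14 C3 alcohol; 15 dibenzyl aldehyde; 16 target.

Ring atoms of the target are O1, C2 (methyl), C3 (formyl, formyl carbon C7), C4 (side chain), C5 (methyl ester), C6. The target is the all‑trans (2S,3R,4R) isomer; this was checked against the SMILES atom by atom.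

## Analysis of the target

- Compound 16 is a monocyclic 3,4‑dihydro‑2H‑pyran whose C5=C6 enol ether is conjugated to a methyl ester on C5 (a β‑alkoxyacrylate). C2 carries a methyl group, C3 a formyl group, and C4 an acetic ester arm whose alcohol part is hydroxytyrosol (10).
- The three stereocentres are contiguous, C2 (S), C3 (R) and C4 (R). The substituents alternate between the ring faces, so methyl/formyl and formyl/arm are both trans.
- C3–H is α to the aldehyde and O1 is β to it. Base can therefore epimerise C3 or expel O1 as a vinylogous carboxylate (ring opening by E1cB).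
- The free catechol does not survive oxidants, and three carboxyl‑derived carbons (C5 ester, side‑chain ester, C7) must be told apart.
- The hard part is not the ring but setting C2 to C4 in one absolute sense when only C3 can be corrected late, and keeping aldehyde and catechol masked until the end.
- The strategy rests on this feature: C4 is the central carbon of a glutarate. One acetic acid arm is C5 with the carbon of its methoxycarbonyl group; the other is the side‑chain CH2CO2R. C6 is only a formyl‑level one‑carbon insert on C5 that is tied back to O1.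
- On the other side, CH3–C2(O1)–C3–C7 is a reduced acetoacetate. In its keto form C3 is labile, and once C2 carries a hydroxyl, that hydroxyl can choose between the two arms on C4.

## Retrosynthetic reasoning

**16 from 15.** The two aryl O–benzyl bonds are cut last. The catechol must be masked during the oxidation that makes the aldehyde, and hydrogenolysis is neutral, so the epimerisable, ring‑opening‑prone β‑alkoxy aldehyde never meets acid or base.

**15 from 14, 13 and 12.** The formyl carbon C7 is traced back through the primary alcohol 14 to the free acid 13 and to the tert‑butyl ester 12. The C3 carboxyl is the only ester in the molecule that acid cleaves, so it can be taken down to the aldehyde level while the C5 and side‑chain esters stay. The forward steps must reduce one free acid beside two esters and oxidise without base.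

**12 from 9 and 11; 9 from 8; 11 from 10.** The acyl–oxygen bond of the side‑chain ester is cut. Acid 9 comes from triester 8 by hydrolysing its only unhindered, unconjugated methyl ester. Alcohol 11 is 10 with both phenols benzylated. Coupling at this stage keeps the expensive partner out of the early steps.

**8 from 6 and 5.** The O1–C6 and C5–C6 bonds of the pyran are cut. C6 is a formyl carbon on the α‑carbon of an ester, held as an enol ether by the C2 oxygen.
- Forward, lactone 5 is formylated at its α‑CH2 (C5) to give 6, and acidic alcoholysis then rearranges 6. The acyl carbon of the lactone becomes the methoxycarbonyl carbon on C5, and O1 moves to the formyl carbon.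
- This reading leaves both arms of C4 at the carboxyl level, so the ring needs no redox step.
- The lactone has two jobs: it marks which arm is formylated (its α‑CH2 is the most acidic C–H), and it passes its C4 configuration to the pyran.
- The other reading, with the lactone carbonyl as C6 of the pyran, would need carboxylation at C5 and selective reduction of one acyl carbon among four. It was not taken.

**5 from 4 and 3 (key disconnection).** The lactone O1–C6 bond (C6 here is the acyl carbon of the lactone) and the C2–H bond are cut. This leads to keto triester 3, in which C4 has two identical arms and C3 is a labile β‑keto ester carbon.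
- Forward, an enzyme reduction must fix C2 and, through dynamic resolution, C3.
- The new hydroxyl must then acylate one of the two diastereotopic arms to fix C4.
- Three stereocentres and the ring come from a racemate with one labile centre.

**3 from 1 and 2.** The C3–C4 bond is cut in the Michael sense. The doubly activated methylene of 1 adds to the β‑carbon of 2, which makes the prochiral glutarate centre in one step from two bulk esters.

## Alternatives that were turned down

**Alternative 1: photocycloaddition and retro‑aldol.**
- Disconnection: C4–C5 and C3–C7.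
- Forward key step: irradiation of the enol A3 with the alkene of lactone A2 gives a cyclobutanol that opens by retro‑aldol to A1. The lactone of A1 must then be opened by the primary hydroxyl of a protected 10 while O1 closes on the hydroxymethylene carbon.
- For: two C–C bonds in one step; C7, C5 and C6 arrive at their final oxidation levels; no carboxyl differentiation and no redox steps. On convergence and on steps after the key step it is stronger than the chosen route.
- Against: the alkene of A2 is unpolarised, so the regiochemistry of the cycloaddition is not secured. Facial selectivity rests on one allylic methyl group. C4 is formed irreversibly and cannot be epimerised. A2 is a β,γ‑unsaturated lactone that tends to slip into conjugation, and it must first be made enantiopure.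
- Comparison: the chosen route forms no C–C bond in its key step, but sets C4 under reversible conditions and takes the absolute configuration from a catalyst acting on a one‑step racemate.

**Alternative 2: enamine Michael closure.**
- Disconnection: C3–C4.
- Forward key step: the aldehyde of A5, as an enamine with a chiral secondary amine, attacks C4 of the tethered dienoate (6‑exo‑trig) to give A4, one deprotection from 16.
- For: it is the shortest plan, every carbon is at its final oxidation level, and C3 and C4 are set together. On step economy it is clearly stronger.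
- Against: the enamine carbon C3 is β to O1, and O1 is part of a good leaving group (a vinylogous carboxylate). E1cB loss of the tether should compete before the ring exists. O1 also donates along C6=C5–C4=C–C=O, so C4 is a weak acceptor and C6 is a second electrophilic site. The catalyst has to work with or against the existing C2 centre.
- Comparison: the chosen route fixes all centres on robust ester‑level intermediates and lets the aldehyde appear only one step before the end.

**Alternative 3: malonate‑tethered Michael lactonisation.**
- Disconnection: C4–C5.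
- Forward key step: the malonate carbanion of A7 adds to C4 of the E‑enoate (6‑exo‑trig) and closes the δ‑lactone A6 with all substituents equatorial.
- For: the key step is a reversible intramolecular addition of a stabilised carbanion and is more predictable than an enzyme screen. C5 already has its ester, the side chain already has its final ester, and C3 needs only one oxidation.
- Against: A7 must be built with C2 and C3 already in place, in a linear prelude of about six steps. After A6 the lactone carbonyl has to be taken down to the enol ether CH beside three other esters, one on the same carbon. The oxidative removal of the 4‑methoxybenzyl ether has to spare an electron‑rich catechol ketal.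
- Comparison: the chosen route also passes through a δ‑lactone but reads its acyl carbon as the C5 ester carbon, so no lactone reduction is needed, and it is shorter overall.

Key step: step 2

## Route

Remark on the chemistry: the ketoreductase is not one named enzyme but the member of a commercial screening panel that shows Prelog (S) selectivity at the acetyl group and syn preference at C3 with compound 3.

Step 1
Reactants: 1 tert‑butyl acetoacetate; 2 dimethyl glutaconate
Product: 3 1‑tert‑butyl 5‑methyl 2‑acetyl‑3‑(2‑methoxy‑2‑oxoethyl)pentanedioate (racemic)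
Conditions: DBU (0.1 equiv), MeCN, 0 °C to rt, 1 in slight excess, slow addition of 2
Reagents that add atoms: none
Why: Michael addition; DBU reversibly deprotonates the doubly activated methylene of 1 and the enolate adds to the β‑carbon of 2, so the new carbon carries two identical CH2CO2Me arms and the acetoacetate carbon is formed racemic and stays labile, as step 2 requires. A catalytic amidine base and slow addition of 2 should suppress self‑addition of 2 and the retro‑Claisen or cyclisation reactions that stoichiometric alkoxide would cause.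

Step 2
Reactants: 3 1‑tert‑butyl 5‑methyl 2‑acetyl‑3‑(2‑methoxy‑2‑oxoethyl)pentanedioate
Product: 5 tert‑butyl (2S,3R,4S)‑4‑(2‑methoxy‑2‑oxoethyl)‑2‑methyl‑6‑oxooxane‑3‑carboxylate, via syn hydroxy triester 4 (not isolated)
Conditions: ketoreductase (Prelog‑selective, NADPH‑dependent), NADP+ (cat.), i‑PrOH (10% v/v), KH2PO4/K2HPO4 buffer (0.1 M, pH 7.0), MgSO4 (2 mM), 30 °C; EtOAc extraction; PPTS (0.2 equiv), toluene, 70 °C, then MeOH distilled off
Reagents that add atoms: none
Why: The enzyme binds one C3 epimer of 3 and transfers hydride from NADPH to the re face of the acetyl carbonyl (methyl in the small pocket, the branched triester residue in the large one), which should give the (S) carbinol at C2. C3 is the α‑carbon of a β‑keto ester, so the slow epimer racemises through the enol in the buffer and the whole racemate should drain into the syn hydroxy triester 4; this is the known dynamic reductive kinetic resolution of α‑alkyl acetoacetates by ketoreductases. Weak acid then lets the C2 hydroxyl attack one of the two diastereotopic methoxycarbonyl groups (addition–elimination at the acyl carbon, 6‑exo‑trig), which forms the O1–C6 lactone bond and closes the δ‑lactone with loss of methanol. The arm that closes decides C4: closure through the arm that leaves the spectator CH2CO2Me group equatorial, beside the equatorial methyl and tert‑butoxycarbonyl groups, passes through the less strained chair‑like transition state and gives the more stable all‑trans lactone 5, whereas the other arm would place that group axial. While methanol is still present the lactonisation is reversible, so the mixture can drift toward 5 before methanol is removed; the closest precedent is acid‑catalysed lactonisation of hydroxy glutarates. The step needs face selectivity (C2) and epimer selectivity (C3) from the enzyme and arm selectivity (C4) from the substrate; the tert‑butyl ester cannot compete because it would give a β‑lactone, and it should survive the pyridinium acid.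

Step 3
Reactants: 5 tert‑butyl (2S,3R,4S)‑4‑(2‑methoxy‑2‑oxoethyl)‑2‑methyl‑6‑oxooxane‑3‑carboxylate
Product: 6 tert‑butyl (2S,3R,4R)‑5‑(hydroxymethylidene)‑4‑(2‑methoxy‑2‑oxoethyl)‑2‑methyl‑6‑oxooxane‑3‑carboxylate
Conditions: LiN(SiMe3)2 (2.2 equiv), THF, −78 °C; HCO2Me (5 equiv), −78 to 0 °C; 1 M HCl, 0 °C
Reagents that add atoms: methyl formate, COC=O
Why: Crossed Claisen formylation; the lactone α‑CH2 (C5) is roughly four pKa units more acidic than the open‑chain CH2CO2Me group and far more than the tertiary C3–H, so the amide base should form the lactone enolate selectively, and C‑formylation gives a β‑dicarbonyl that the second equivalent of base holds as its enolate, which also shields the lactone from methoxide. No stereocentre is formed; C4 keeps its configuration and only its descriptor changes because C5 becomes trigonal.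

Step 4
Reactants: 6 tert‑butyl (2S,3R,4R)‑5‑(hydroxymethylidene)‑4‑(2‑methoxy‑2‑oxoethyl)‑2‑methyl‑6‑oxooxane‑3‑carboxylate
Product: 8 3‑tert‑butyl 5‑methyl (2S,3R,4R)‑4‑(2‑methoxy‑2‑oxoethyl)‑2‑methyl‑3,4‑dihydro‑2H‑pyran‑3,5‑dicarboxylate, via cyclic methyl acetal 7 (not isolated)
Conditions: CSA (0.2 equiv), MeOH, rt; pyridine (0.3 equiv), concentrate; toluene, 90 °C (−MeOH)
Reagents that add atoms: methanol, CO
Why: Korte acyl‑lactone rearrangement; acid methanolysis opens the α‑formyl lactone so that its acyl carbon becomes the C5 methoxycarbonyl group, the released C2 hydroxyl closes on the formyl carbon to the cyclic methyl acetal 7, and the pyridinium sulfonate then eliminates methanol to the conjugated enol ether, the thermodynamic sink. Only the formylated arm can enter the ring, so the arm selection of step 2 is carried over to C4; C2 and C3 are not touched under acid and the buffered acid should spare the tert‑butyl ester.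

Step 5
Reactants: 8 3‑tert‑butyl 5‑methyl (2S,3R,4R)‑4‑(2‑methoxy‑2‑oxoethyl)‑2‑methyl‑3,4‑dihydro‑2H‑pyran‑3,5‑dicarboxylate
Product: 9 [(2S,3R,4R)‑3‑(tert‑butoxycarbonyl)‑5‑(methoxycarbonyl)‑2‑methyl‑3,4‑dihydro‑2H‑pyran‑4‑yl]acetic acid
Conditions: LiOH·H2O (1.1 equiv), THF/H2O (3:1), 0 °C; 1 M HCl to pH 3
Reagents that add atoms: lithium hydroxide, [Li+].[OH-]
Why: Saponification by acyl–oxygen cleavage; hydroxide attacks the only unhindered, unconjugated ester, while the C5 ester is a vinylogous carbonate and the C3 ester is tert‑butyl and α‑branched, so both should react far more slowly at 0 °C with one equivalent of base.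

Step 6
Reactants: 10 hydroxytyrosol
Product: 11 2‑[3,4‑bis(benzyloxy)phenyl]ethan‑1‑ol
Conditions: BnBr (2.1 equiv), K2CO3 (2.5 equiv), acetone, reflux, N2
Reagents that add atoms: benzyl bromide, BrCc1ccccc1
Why: Williamson ether synthesis; the carbonate deprotonates only the phenols, so both catechol oxygens are benzylated and the primary alcohol stays free.

Step 7
Reactants: 9 [(2S,3R,4R)‑3‑(tert‑butoxycarbonyl)‑5‑(methoxycarbonyl)‑2‑methyl‑3,4‑dihydro‑2H‑pyran‑4‑yl]acetic acid; 11 2‑[3,4‑bis(benzyloxy)phenyl]ethan‑1‑ol
Product: 12 3‑tert‑butyl 5‑methyl (2S,3R,4R)‑4‑{2‑[2‑(3,4‑bis(benzyloxy)phenyl)ethoxy]‑2‑oxoethyl}‑2‑methyl‑3,4‑dihydro‑2H‑pyran‑3,5‑dicarboxylate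
Conditions: EDC·HCl (1.3 equiv), DMAP (0.1 equiv), CH2Cl2, 0 °C to rt
Reagents that add atoms: none
Why: Steglich esterification; the carbodiimide activates the unhindered CH2CO2H group and DMAP passes the acyl group to the primary alcohol of 11, with no stereocentre α to the activated carboxyl.

Step 8
Reactants: 12 3‑tert‑butyl 5‑methyl (2S,3R,4R)‑4‑{2‑[2‑(3,4‑bis(benzyloxy)phenyl)ethoxy]‑2‑oxoethyl}‑2‑methyl‑3,4‑dihydro‑2H‑pyran‑3,5‑dicarboxylate
Product: 13 (2S,3R,4R)‑4‑{2‑[2‑(3,4‑bis(benzyloxy)phenyl)ethoxy]‑2‑oxoethyl}‑5‑(methoxycarbonyl)‑2‑methyl‑3,4‑dihydro‑2H‑pyran‑3‑carboxylic acid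
Conditions: TFA/CH2Cl2 (1:4), 0 °C to rt
Reagents that add atoms: none
Why: Acidolysis of the tert‑butyl ester by alkyl–oxygen cleavage through the tert‑butyl cation; methyl and primary alkyl esters, aryl benzyl ethers and the β‑alkoxyacrylate should be stable to anhydrous TFA over the short reaction time.

Step 9
Reactants: 13 (2S,3R,4R)‑4‑{2‑[2‑(3,4‑bis(benzyloxy)phenyl)ethoxy]‑2‑oxoethyl}‑5‑(methoxycarbonyl)‑2‑methyl‑3,4‑dihydro‑2H‑pyran‑3‑carboxylic acid
Product: 14 methyl (2S,3S,4R)‑4‑{2‑[2‑(3,4‑bis(benzyloxy)phenyl)ethoxy]‑2‑oxoethyl}‑3‑(hydroxymethyl)‑2‑methyl‑3,4‑dihydro‑2H‑pyran‑5‑carboxylate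
Conditions: BH3·SMe2 (2.5 equiv), THF, 0 °C to rt; MeOH then H2O
Reagents that add atoms: none
Why: Borane reduces a free carboxylic acid through its acyloxyborane much faster than esters, and the electron‑poor C5=C6 bond of the β‑alkoxyacrylate is a poor partner for hydroboration, so only C7 should be reduced. The C3 descriptor changes by priority only, and the alcohol is oxidised at once to forestall lactonisation onto the side‑chain ester.

Step 10
Reactants: 14 methyl (2S,3S,4R)‑4‑{2‑[2‑(3,4‑bis(benzyloxy)phenyl)ethoxy]‑2‑oxoethyl}‑3‑(hydroxymethyl)‑2‑methyl‑3,4‑dihydro‑2H‑pyran‑5‑carboxylate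
Product: 15 methyl (2S,3R,4R)‑4‑{2‑[2‑(3,4‑bis(benzyloxy)phenyl)ethoxy]‑2‑oxoethyl}‑3‑formyl‑2‑methyl‑3,4‑dihydro‑2H‑pyran‑5‑carboxylate
Conditions: Dess–Martin periodinane (1.3 equiv), CH2Cl2, 0 °C to rt
Reagents that add atoms: none
Why: Dess–Martin oxidation of the primary alcohol to the aldehyde without base, so C3 should not epimerise and O1 should not be eliminated; benzyl ethers and the enol ether are inert to the periodinane.

Step 11
Reactants: 15 methyl (2S,3R,4R)‑4‑{2‑[2‑(3,4‑bis(benzyloxy)phenyl)ethoxy]‑2‑oxoethyl}‑3‑formyl‑2‑methyl‑3,4‑dihydro‑2H‑pyran‑5‑carboxylate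
Product: 16 methyl (2S,3R,4R)‑4‑{2‑[2‑(3,4‑dihydroxyphenyl)ethoxy]‑2‑oxoethyl}‑3‑formyl‑2‑methyl‑3,4‑dihydro‑2H‑pyran‑5‑carboxylate
Conditions: H2 (1 atm), Pd/C (10%), EtOAc, rt
Reagents that add atoms: none
Why: Hydrogenolysis of the two aryl benzyl ethers under neutral conditions; the trisubstituted push–pull C5=C6 bond and the aliphatic aldehyde should be reduced much more slowly than the O–benzyl bonds are cleaved, and no acid or base reaches the labile C3 centre.

## Compound list

1 | tert‑butyl acetoacetate | CC(=O)CC(=O)OC(C)(C)C | starting material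
2 | dimethyl glutaconate (dimethyl (2E)‑pent‑2‑enedioate) | COC(=O)/C=C/CC(=O)OC | starting material
3 | 1‑tert‑butyl 5‑methyl 2‑acetyl‑3‑(2‑methoxy‑2‑oxoethyl)pentanedioate (racemic, labile centre drawn without descriptor) | CC(=O)C(C(=O)OC(C)(C)C)C(CC(=O)OC)CC(=O)OC | intermediate
4 | 1‑tert‑butyl 5‑methyl (2R)‑2‑[(1S)‑1‑hydroxyethyl]‑3‑(2‑methoxy‑2‑oxoethyl)pentanedioate | C[C@H](O)[C@H](C(=O)OC(C)(C)C)C(CC(=O)OC)CC(=O)OC | intermediate (not isolated)
5 | tert‑butyl (2S,3R,4S)‑4‑(2‑methoxy‑2‑oxoethyl)‑2‑methyl‑6‑oxooxane‑3‑carboxylate | O=C1O[C@@H](C)[C@H](C(=O)OC(C)(C)C)[C@@H](CC(=O)OC)C1 | intermediate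
6 | tert‑butyl (2S,3R,4R)‑5‑(hydroxymethylidene)‑4‑(2‑methoxy‑2‑oxoethyl)‑2‑methyl‑6‑oxooxane‑3‑carboxylate (enol form, in equilibrium with the aldehyde tautomer; double‑bond geometry not fixed) | O=C1O[C@@H](C)[C@H](C(=O)OC(C)(C)C)[C@@H](CC(=O)OC)C1=CO | intermediate
7 | 3‑tert‑butyl 5‑methyl (2S,3R,4R)‑6‑methoxy‑4‑(2‑methoxy‑2‑oxoethyl)‑2‑methyloxane‑3,5‑dicarboxylate (mixture at C5 and C6) | COC1O[C@@H](C)[C@H](C(=O)OC(C)(C)C)[C@@H](CC(=O)OC)C1C(=O)OC | intermediate (not isolated)
8 | 3‑tert‑butyl 5‑methyl (2S,3R,4R)‑4‑(2‑methoxy‑2‑oxoethyl)‑2‑methyl‑3,4‑dihydro‑2H‑pyran‑3,5‑dicarboxylate | COC(=O)C1=CO[C@@H](C)[C@H](C(=O)OC(C)(C)C)[C@H]1CC(=O)OC | intermediate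
9 | [(2S,3R,4R)‑3‑(tert‑butoxycarbonyl)‑5‑(methoxycarbonyl)‑2‑methyl‑3,4‑dihydro‑2H‑pyran‑4‑yl]acetic acid | COC(=O)C1=CO[C@@H](C)[C@H](C(=O)OC(C)(C)C)[C@H]1CC(=O)O | intermediate
10 | hydroxytyrosol | OCCc1ccc(O)c(O)c1 | starting material
11 | 2‑[3,4‑bis(benzyloxy)phenyl]ethan‑1‑ol | OCCc1ccc(OCc2ccccc2)c(OCc2ccccc2)c1 | intermediate
12 | 3‑tert‑butyl 5‑methyl (2S,3R,4R)‑4‑{2‑[2‑(3,4‑bis(benzyloxy)phenyl)ethoxy]‑2‑oxoethyl}‑2‑methyl‑3,4‑dihydro‑2H‑pyran‑3,5‑dicarboxylate | COC(=O)C1=CO[C@@H](C)[C@H](C(=O)OC(C)(C)C)[C@H]1CC(=O)OCCc1ccc(OCc2ccccc2)c(OCc2ccccc2)c1 | intermediate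
13 | (2S,3R,4R)‑4‑{2‑[2‑(3,4‑bis(benzyloxy)phenyl)ethoxy]‑2‑oxoethyl}‑5‑(methoxycarbonyl)‑2‑methyl‑3,4‑dihydro‑2H‑pyran‑3‑carboxylic acid | COC(=O)C1=CO[C@@H](C)[C@H](C(=O)O)[C@H]1CC(=O)OCCc1ccc(OCc2ccccc2)c(OCc2ccccc2)c1 | intermediate
14 | methyl (2S,3S,4R)‑4‑{2‑[2‑(3,4‑bis(benzyloxy)phenyl)ethoxy]‑2‑oxoethyl}‑3‑(hydroxymethyl)‑2‑methyl‑3,4‑dihydro‑2H‑pyran‑5‑carboxylate | COC(=O)C1=CO[C@@H](C)[C@H](CO)[C@H]1CC(=O)OCCc1ccc(OCc2ccccc2)c(OCc2ccccc2)c1 | intermediate
15 | methyl (2S,3R,4R)‑4‑{2‑[2‑(3,4‑bis(benzyloxy)phenyl)ethoxy]‑2‑oxoethyl}‑3‑formyl‑2‑methyl‑3,4‑dihydro‑2H‑pyran‑5‑carboxylate | COC(=O)C1=CO[C@@H](C)[C@H](C=O)[C@H]1CC(=O)OCCc1ccc(OCc2ccccc2)c(OCc2ccccc2)c1 | intermediate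
16 | methyl (2S,3R,4R)‑4‑{2‑[2‑(3,4‑dihydroxyphenyl)ethoxy]‑2‑oxoethyl}‑3‑formyl‑2‑methyl‑3,4‑dihydro‑2H‑pyran‑5‑carboxylate | COC(=O)C1=CO[C@@H](C)[C@H](C=O)[C@H]1CC(=O)OCCc1ccc(O)c(O)c1 | target

## Step count and risk

Total: 11 steps. Longest linear sequence: 10 steps (steps 1 to 5 and 7 to 11); step 6 is a one‑step side branch.

**Step 2 (key step).**
- Most likely failure: no panel enzyme accepts the ketone, because the α‑substituent is a branched diester. The enzyme may also reduce with anti preference, or the arm selection in the lactonisation may be only moderate, since an axial arm on C4 costs little in a δ‑lactone. A minor lactone can be returned to 4 by acid methanolysis and cyclised again.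
- Fallback: setting out from 3, chelation‑controlled reduction with Zn(BH4)2 in Et2O at −20 °C should give the racemic syn hydroxy triester F1. Candida antarctica lipase B with vinyl acetate should then acylate the (1R) alcohol (Kazlauskas rule) to the acetate of the unwanted enantiomer F2 and leave 4 unacylated. After separation the route is rejoined at 4, which is lactonised as in step 2. The cost is half of the material.

**Step 3.**
- Most likely failure: loss of site selectivity in the enolisation. Formylation of the side‑chain ester, or deprotonation at C3 followed by β‑elimination of the lactone oxygen, would compete if the base is not discriminating enough.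
- Fallback: setting out from 5, condensation with tert‑butoxybis(dimethylamino)methane in toluene at 80 °C needs no strong base and reacts with lactones in preference to open‑chain esters. It should give the dimethylaminomethylene lactone F3. Brief hydrolysis with 1 M HCl in THF returns to the route at 6.

**Step 4.**
- Most likely failure: acid cleavage of the tert‑butyl ester during methanolysis, or a stall at the acetal stage because methanol is not eliminated under the mild acid.
- Fallback: setting out from 6, O‑methylation of the acidic enol with Me3SiCHN2 in MeOH/toluene gives the methoxymethylene lactone F4. Catalytic NaOMe in MeOH at 0 °C opens the lactone under basic conditions, which the tert‑butyl ester tolerates, to the open‑chain hydroxy methoxyacrylate F5. PPTS in toluene at 80 °C then closes O1 onto C6 by transetherification with loss of methanol, rejoining the route at 8.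

**Step 9.**
- Most likely failure: hydroboration of the enol ether or slow reduction of the side‑chain ester by excess borane. The new alcohol may also lactonise onto the side‑chain ester and release 11.
- Fallback: setting out from 13, coupling with EtSH (EDC·HCl, DMAP cat., CH2Cl2) gives the S‑ethyl thioester F6. Fukuyama reduction (Et3SiH, Pd/C, acetone, rt) takes it directly to the aldehyde, rejoining the route at 15 without passing through 14.

**Step 11.**
- Most likely failure: over‑reduction of the aldehyde or of the C5=C6 bond during hydrogenolysis. Epimerisation or ring opening of the product during prolonged contact with the catalyst is the second risk.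
- Fallback: setting out from 15, Lewis‑acid debenzylation with BCl3 and pentamethylbenzene as cation trap in CH2Cl2 at −78 °C removes both benzyl groups without hydrogen and arrives directly at 16. No new intermediate is formed.

## Further compounds

F1 | step 2 | racemic syn hydroxy triester (4 together with its enantiomer) | C[C@H](O)[C@H](C(=O)OC(C)(C)C)C(CC(=O)OC)CC(=O)OC.C[C@@H](O)[C@@H](C(=O)OC(C)(C)C)C(CC(=O)OC)CC(=O)OC
F2 | step 2 | 1‑tert‑butyl 5‑methyl (2S)‑2‑[(1R)‑1‑acetoxyethyl]‑3‑(2‑methoxy‑2‑oxoethyl)pentanedioate | C[C@@H](OC(C)=O)[C@@H](C(=O)OC(C)(C)C)C(CC(=O)OC)CC(=O)OC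
F3 | step 3 | tert‑butyl (2S,3R,4R)‑5‑[(dimethylamino)methylidene]‑4‑(2‑methoxy‑2‑oxoethyl)‑2‑methyl‑6‑oxooxane‑3‑carboxylate | O=C1O[C@@H](C)[C@H](C(=O)OC(C)(C)C)[C@@H](CC(=O)OC)C1=CN(C)C
F4 | step 4 | tert‑butyl (2S,3R,4R)‑5‑(methoxymethylidene)‑4‑(2‑methoxy‑2‑oxoethyl)‑2‑methyl‑6‑oxooxane‑3‑carboxylate | O=C1O[C@@H](C)[C@H](C(=O)OC(C)(C)C)[C@@H](CC(=O)OC)C1=COC
F5 | step 4 | 1‑tert‑butyl 5‑methyl (2R,3R)‑2‑[(1S)‑1‑hydroxyethyl]‑3‑(2‑methoxy‑2‑oxoethyl)‑4‑(methoxymethylidene)pentanedioate | C[C@H](O)[C@H](C(=O)OC(C)(C)C)[C@@H](CC(=O)OC)C(=COC)C(=O)OC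
F6 | step 9 | methyl (2S,3R,4R)‑4‑{2‑[2‑(3,4‑bis(benzyloxy)phenyl)ethoxy]‑2‑oxoethyl}‑3‑[(ethylsulfanyl)carbonyl]‑2‑methyl‑3,4‑dihydro‑2H‑pyran‑5‑carboxylate | COC(=O)C1=CO[C@@H](C)[C@H](C(=O)SCC)[C@H]1CC(=O)OCCc1ccc(OCc2ccccc2)c(OCc2ccccc2)c1
F0 | step 11 | none | none
A1 | alternative 1 | 5‑formyl‑6‑methyl δ‑lactone carrying the hydroxymethylene ester on C4 | O=C1C[C@@H](/C(C(=O)OC)=C/O)[C@@H](C=O)[C@H](C)O1
A2 | alternative 1 | (6S)‑6‑methyl‑3,6‑dihydro‑2H‑pyran‑2‑one | O=C1CC=C[C@H](C)O1
A3 | alternative 1 | methyl 2‑formyl‑3‑hydroxyprop‑2‑enoate (enol of methyl diformylacetate) | COC(=O)C(C=O)=CO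
A4 | alternative 2 | catechol acetonide of the target | COC(=O)C1=CO[C@@H](C)[C@H](C=O)[C@H]1CC(=O)OCCc1ccc2OC(C)(C)Oc2c1
A5 | alternative 2 | open‑chain aldehyde tethered through O1 to the alkoxydienoate | O=CC[C@H](C)O/C=C(\C=C\C(=O)OCCc1ccc2OC(C)(C)Oc2c1)C(=O)OC
A6 | alternative 3 | all‑equatorial δ‑lactone with C5 methyl ester, C4 acetate arm and C3 4‑methoxybenzyloxymethyl group | O=C1O[C@@H](C)[C@H](COCc2ccc(OC)cc2)[C@@H](CC(=O)OCCc2ccc3OC(C)(C)Oc3c2)[C@@H]1C(=O)OC
A7 | alternative 3 | methyl malonate of the C2 alcohol carrying the E‑enoate | COC(=O)CC(=O)O[C@@H](C)[C@H](COCc1ccc(OC)cc1)/C=C/C(=O)OCCc1ccc2OC(C)(C)Oc2c1
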